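**Retrosynthetic overview**
1. Target 20 ⇐ epoxy alcohol 16 by two late acylations (C6 veratrate, then C2 acetate); 16 ⇐ hydroazulenone 12 by reduction, CO2Me → CH3 and OH-directed epoxidation.
2. Key disconnection: 12 ⇐ acyclic silyloxydiene ketone 7 + vinyldiazoacetate 9 in one flask: Rh(II) cyclopropanation → divinylcyclopropane (Cope) rearrangement → intramolecular Mukaiyama aldol.
3. Ring order: transient cyclopropane → seven-membered ring (sets C1) → five-membered ring (sets C4, C5), all in step 5; the oxirane is closed in step 8.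
4. 7 ⇐ asymmetric boron aldol (sets C2) of 3-methylbutan-2-one with (E)-2-methyl-4-oxopent-2-enal, itself from mesityl oxide.

Numbering: bicyclic compounds carry daucane numbers (C1 = angular-CH3 carbon, C2 = CH–O, C3 = CH2, C4 = C(OH)iPr, C5 = ring-fusion CH, C6 = CH–O, C7, C8/C9 = alkene/epoxide carbons, C10).
Assumption: the absolute sense of the two reagent-controlled steps follows the accepted models ((+)-Ipc2B methyl-ketone enolate → Si face of the aldehyde in step 2; Rh2(R-DOSP)4 → the (1R,2S)-cyclopropane in step 5); if either is reversed on these substrates, the antipodal reagent is used and nothing else changes.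

**Step 1**
Reactants: 1 mesityl oxide
Product: 3 (E)-2-methyl-4-oxopent-2-enal, via allylic alcohol 2 (not isolated)
Conditions: SeO2 (1.2 equiv), 1,4-dioxane/H2O, reflux
Reagents that add atoms: selenium dioxide, O=[Se]=O
Why: SeO2 allylic oxidation (ene reaction then [2,3]-shift) attacks the (E)-methyl of the trisubstituted alkene, as it does in isophorone and senecioate esters, so the trans enal geometry needed in step 5 is fixed here.

**Step 2**
Reactants: 3 (E)-2-methyl-4-oxopent-2-enal; 4 3-methylbutan-2-one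
Product: 6 (3E,5S)-5-hydroxy-4,8-dimethylnon-3-ene-2,7-dione, via enol diisopinocampheylborinate 5 (not isolated)
Conditions: 4, (+)-Ipc2BCl, Et3N, Et2O, −78 → 0 °C; then 3, −78 → −20 °C; then MeOH, pH 7 buffer, 30% H2O2, 0 °C
Reagents that add atoms: none
Why: Paterson boron aldol: the kinetic methyl-side boron enolate adds only to the aldehyde (not the enone carbonyl) through a cyclic transition state, and the Ipc ligands set C2 as (S) (about 75–90% ee expected; upgraded in step 5, where catalyst control turns the minor enantiomer into a separable diastereomer).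

**Step 3**
Reactants: 6 (3E,5S)-5-hydroxy-4,8-dimethylnon-3-ene-2,7-dione
Product: 7 (5S,6E)-5,8-bis(tert-butyldimethylsilyloxy)-2,6-dimethylnona-6,8-dien-3-one
Conditions: TBSOTf (2.3 equiv), Et3N, CH2Cl2, −78 → 0 °C
Reagents that add atoms: tert-butyldimethylsilyl trifluoromethanesulfonate, CC(C)(C)[Si](C)(C)OS(=O)(=O)C(F)(F)F
Why: Soft enolisation/silylation protects the alcohol and converts the unhindered enone methyl ketone into the cross-conjugated 2-silyloxy-1,3-diene, while the α-branched isopropyl ketone next to CH(OTBS) enolises much more slowly; no stereocentre is touched.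

**Step 4**
Reactants: 8 methyl but-3-enoate
Product: 9 methyl 2-diazobut-3-enoate
Conditions: p-ABSA, DBU, MeCN, 0 °C; used cold and at once
Reagents that add atoms: 4-acetamidobenzenesulfonyl azide, CC(=O)Nc1ccc(cc1)S(=O)(=O)N=[N+]=[N-]
Why: Regitz diazo transfer to the doubly activated (allylic, α-ester) CH2 gives the vinyldiazoacetate, which must be used fresh because it slowly cyclises to a pyrazole.

**Step 5 (key step)**
Reactants: 7 (5S,6E)-5,8-bis(tert-butyldimethylsilyloxy)-2,6-dimethylnona-6,8-dien-3-one; 9 methyl 2-diazobut-3-enoate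
Product: 12 methyl (1S,2S,4S,5S)-2-(tert-butyldimethylsilyloxy)-4-hydroxy-4-isopropyl-1-methyl-6-oxohydroazulen-8-ene-8-carboxylate (daucane numbering), via cis-divinylcyclopropane 10 (not isolated), via cycloheptadienyl silyl enol ether 11 (not isolated)
Conditions: Rh2(R-DOSP)4 (1 mol %), heptane, 9 (2.5 equiv) added slowly at −20 °C, then 80 °C; cool to −78 °C, CH2Cl2, TiCl4 (1.5 equiv); then H2O
Reagents that add atoms: none
Why: Davies formal [4+3]: the donor/acceptor Rh carbenoid cyclopropanates only the electron-rich terminal enol-ether C=C under catalyst control with the two alkenyl groups cis; the boat divinylcyclopropane (Cope) rearrangement transfers that chirality to the quaternary C1 (the (E)-alkene puts CH3 inside) and gives a regiodefined C5=C6 silyl enol ether; TiCl4 then closes the cyclopentane by intramolecular Mukaiyama aldol onto the isopropyl ketone, the chelated titanium aldolate placing O4 cis to C6, and the transition state with the small CH3 (not the C2–OTBS carbon) next to C6 giving the trans ring fusion (C5 is also epimerisable to this isomer).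

**Step 6**
Reactants: 12 keto ester from step 5
Product: 13 (1S,2S,4S,5R,6S)-2-(tert-butyldimethylsilyloxy)-8-(hydroxymethyl)-4-isopropyl-1-methylhydroazulen-8-ene-4,6-diol
Conditions: DIBAL-H (6 equiv), THF, −78 → 0 °C; Rochelle salt
Reagents that add atoms: none
Why: DIBAL reduces the ester to the allylic alcohol and the β-hydroxy ketone through an aluminium chelate with external hydride attack from the face opposite the angular methyl, giving the 4,6-syn diol (C6–OH cis to C4–OH and C1–CH3).

**Step 7**
Reactants: 13 triol from step 6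
Product: 15 (1S,2S,4S,5R,6S)-2-(tert-butyldimethylsilyloxy)-4-isopropyl-1,8-dimethylhydroazulen-8-ene-4,6-diol, via allylic mesylate 14 (not isolated)
Conditions: MsCl (1.1 equiv), Et3N, THF, −40 °C; then LiBHEt3 (6 equiv), −40 → 0 °C
Reagents that add atoms: none
Why: Selective sulfonylation of the primary allylic alcohol (the axial secondary and the tertiary OH react far more slowly) followed by SN2 hydride displacement with Super-Hydride turns CH2OH into the C8 methyl without moving the double bond.

**Step 8**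
Reactants: 15 alkene diol from step 7
Product: 16 (1S,2S,4S,5R,6S,8R,9S)-2-(tert-butyldimethylsilyloxy)-8,9-epoxy-4-isopropyl-1,8-dimethylhydroazulane-4,6-diol
Conditions: VO(acac)2 (5 mol %), TBHP, CH2Cl2, 0 °C → rt
Reagents that add atoms: tert-butyl hydroperoxide, CC(C)(C)OO
Why: Vanadium-catalysed hydroxyl-directed epoxidation: the axial homoallylic C6–OH (with C4–OH on the same face) binds the vanadium peroxide and delivers oxygen to its own face of C8=C9, setting C8 and C9.

**Step 9**
Reactants: 16 epoxy diol from step 8; 17 3,4-dimethoxybenzoyl chloride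
Product: 18 the C6 3,4-dimethoxybenzoate of 16
Conditions: 17 (1.5 equiv), DMAP (0.3 equiv), Et3N, CH2Cl2, rt
Reagents that add atoms: none
Why: DMAP-catalysed acylation (nucleophilic catalysis) of the only secondary alcohol; the tertiary C4–OH does not react and the epoxide is untouched.

**Step 10**
Reactants: 18 silyl ether from step 9
Product: 19 the C2 alcohol (2,4-diol 6-veratrate)
Conditions: TBAF, AcOH (1:1, 3 equiv), THF, rt → 45 °C
Reagents that add atoms: none
Why: Fluoride-mediated desilylation, buffered with acetic acid so that the ester and epoxide survive and no acyl migration occurs.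

**Step 11**
Reactants: 19 diol from step 10
Product: 20 target, (1S,2S,4S,5R,6S,8R,9S)-2-acetoxy-8,9-epoxy-4-hydroxy-4-isopropyl-1,8-dimethylhydroazulan-6-yl 3,4-dimethoxybenzoate (CNP0330776.1)
Conditions: Ac2O, DMAP (cat.), pyridine, CH2Cl2, 0 °C → rt
Reagents that add atoms: acetic anhydride, CC(=O)OC(C)=O
Why: DMAP-catalysed acetylation of the secondary C2–OH; the tertiary C4–OH is inert under these mild conditions.

**Compound list**
1 | mesityl oxide (4-methylpent-3-en-2-one) | CC(=O)C=C(C)C | starting material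
2 | (E)-5-hydroxy-4-methylpent-3-en-2-one | CC(=O)/C=C(C)/CO | intermediate (not isolated)
3 | (E)-2-methyl-4-oxopent-2-enal | CC(=O)/C=C(C)/C=O | intermediate
4 | 3-methylbutan-2-one | CC(=O)C(C)C | starting material
5 | 3-methylbut-1-en-2-yl bis[(+)-isopinocampheyl]borinate | C=C(C(C)C)OB([C@H]1C[C@H]2C[C@@H]([C@@H]1C)C2(C)C)[C@H]1C[C@H]2C[C@@H]([C@@H]1C)C2(C)C | intermediate (not isolated)
6 | (3E,5S)-5-hydroxy-4,8-dimethylnon-3-ene-2,7-dione | CC(C)C(=O)C[C@H](O)/C(C)=C/C(C)=O | intermediate
7 | (5S,6E)-5,8-bis(tert-butyldimethylsilyloxy)-2,6-dimethylnona-6,8-dien-3-one | CC(C)C(=O)C[C@H](O[Si](C)(C)C(C)(C)C)/C(C)=C/C(=C)O[Si](C)(C)C(C)(C)C | intermediate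
8 | methyl but-3-enoate | C=CCC(=O)OC | starting material
9 | methyl 2-diazobut-3-enoate | C=CC(=[N+]=[N-])C(=O)OC | intermediate
10 | methyl (1R,2S)-2-(tert-butyldimethylsilyloxy)-2-[(1E,3S)-3-(tert-butyldimethylsilyloxy)-2,6-dimethyl-5-oxohept-1-en-1-yl]-1-vinylcyclopropane-1-carboxylate (alkenyl groups cis) | C=C[C@]1(C(=O)OC)C[C@]1(O[Si](C)(C)C(C)(C)C)/C=C(C)/[C@@H](O[Si](C)(C)C(C)(C)C)CC(=O)C(C)C | intermediate (not isolated)
11 | methyl (4S)-6-(tert-butyldimethylsilyloxy)-4-[(1S)-1-(tert-butyldimethylsilyloxy)-4-methyl-3-oxopentyl]-4-methylcyclohepta-1,5-diene-1-carboxylate | CC(C)C(=O)C[C@H](O[Si](C)(C)C(C)(C)C)[C@@]1(C)CC=C(C(=O)OC)CC(O[Si](C)(C)C(C)(C)C)=C1 | intermediate (not isolated)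
12 | trans-fused hydroazulenone, daucane numbering: 1-CH3, 2-OTBS, 4-OH, 4-iPr, 6-oxo, 8-CO2Me, C8=C9; (1S,2S,4S,5S); 1-CH3, 2-O and 4-OH on one face, H-5 and iPr on the other | O=C1CC(C(=O)OC)=CC[C@]2(C)[C@@H](O[Si](C)(C)C(C)(C)C)C[C@](O)(C(C)C)[C@@H]12 | intermediate
13 | as 12 but 6-OH (cis to 4-OH and 1-CH3) and 8-CH2OH; (1S,2S,4S,5R,6S) | O[C@H]1CC(CO)=CC[C@]2(C)[C@@H](O[Si](C)(C)C(C)(C)C)C[C@](O)(C(C)C)[C@@H]12 | intermediate
14 | primary allylic methanesulfonate of 13 | O[C@H]1CC(COS(C)(=O)=O)=CC[C@]2(C)[C@@H](O[Si](C)(C)C(C)(C)C)C[C@](O)(C(C)C)[C@@H]12 | intermediate (not isolated)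
15 | (1S,2S,4S,5R,6S)-2-(tert-butyldimethylsilyloxy)dauc-8-ene-4,6-diol | O[C@H]1CC(C)=CC[C@]2(C)[C@@H](O[Si](C)(C)C(C)(C)C)C[C@](O)(C(C)C)[C@@H]12 | intermediate
16 | (1S,2S,4S,5R,6S,8R,9S)-2-(tert-butyldimethylsilyloxy)-8,9-epoxydaucane-4,6-diol (epoxide O cis to 6-OH) | O[C@H]1C[C@@]2(C)O[C@H]2C[C@]2(C)[C@@H](O[Si](C)(C)C(C)(C)C)C[C@](O)(C(C)C)[C@@H]12 | intermediate
17 | 3,4-dimethoxybenzoyl chloride | COc1ccc(C(Cl)=O)cc1OC | starting material
18 | 6-O-(3,4-dimethoxybenzoyl) derivative of 16 | COc1ccc(C(=O)O[C@H]2C[C@@]3(C)O[C@H]3C[C@]3(C)[C@@H](O[Si](C)(C)C(C)(C)C)C[C@](O)(C(C)C)[C@@H]23)cc1OC | intermediate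
19 | (1S,2S,4S,5R,6S,8R,9S)-8,9-epoxy-2,4-dihydroxydaucan-6-yl 3,4-dimethoxybenzoate | COc1ccc(C(=O)O[C@H]2C[C@@]3(C)O[C@H]3C[C@]3(C)[C@@H](O)C[C@](O)(C(C)C)[C@@H]23)cc1OC | intermediate
20 | (1S,2S,4S,5R,6S,8R,9S)-2-acetoxy-8,9-epoxy-4-hydroxydaucan-6-yl 3,4-dimethoxybenzoate | COc1ccc(C(=O)O[C@H]2C[C@@]3(C)O[C@H]3C[C@]3(C)[C@@H](OC(C)=O)C[C@](O)(C(C)C)[C@@H]23)cc1OC | target

**Totals and risks**
Total steps: 11. Longest linear sequence: 10 (steps 1–3 and 5–11; step 4 is a one-step side branch).

The step most likely to fail is step 5. The cyclopropanation must place the two alkenyl groups cis on a 1,1-disubstituted enol ether (a trans isomer would need about 140 °C to isomerise), and the Lewis-acid aldol onto a hindered ketone must give the trans-fused, O4/C6-cis isomer. The fallback sets out from 7 (with 9) and comes back at 12: the Rh step is stopped after the Cope stage and silyl enol ether 11 is isolated; NBS (THF, −78 °C) converts it into the C5-bromo ketone, methyl 5-bromo-4-[(1S)-1-(tert-butyldimethylsilyloxy)-4-methyl-3-oxopentyl]-4-methyl-6-oxocyclohept-1-ene-1-carboxylate F1; SmI2 (THF, −78 °C) then generates the samarium(III) enolate regiospecifically at C5, which closes the five-membered ring by a chelated Reformatsky-type aldol to give 12.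

Second is step 3, where the isopropyl ketone may also be enol-silylated. The fallback sets out from 3 and comes back at 7, building the dienol ether before the second ketone exists: TBSOTf/Et3N converts 3 (whose aldehyde cannot enolise) into (E)-4-(tert-butyldimethylsilyloxy)-2-methylpenta-2,4-dienal F2; boron enolate 5 adds to it (diethanolamine work-up) to give (5S,6E)-8-(tert-butyldimethylsilyloxy)-5-hydroxy-2,6-dimethylnona-6,8-dien-3-one F3; TBSCl/imidazole in DMF, which cannot enolise a ketone, gives 7.

Third is step 7, where mesylation may be unselective or the C6 alkoxide may attack the allylic mesylate. The fallback sets out from 13 and comes back at 15, delivering hydride through a π-allyl palladium complex instead of by SN2: selective acetylation of the primary allylic alcohol (AcCl, 2,4,6-collidine, CH2Cl2, −78 °C) gives the C8-acetoxymethyl diol F4, and Pd(PPh3)4/Bu3SnH (THF, rt) transfers hydride to the less hindered CH2 terminus to give 15.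

**Further compounds**
F1 | step 5 | methyl 5-bromo-4-[(1S)-1-(tert-butyldimethylsilyloxy)-4-methyl-3-oxopentyl]-4-methyl-6-oxocyclohept-1-ene-1-carboxylate (C4 as in 11, C5 epimer mixture) | CC(C)C(=O)C[C@H](O[Si](C)(C)C(C)(C)C)[C@@]1(C)CC=C(C(=O)OC)CC(=O)C1Br
F2 | step 3 | (E)-4-(tert-butyldimethylsilyloxy)-2-methylpenta-2,4-dienal | C=C(O[Si](C)(C)C(C)(C)C)/C=C(C)/C=O
F3 | step 3 | (5S,6E)-8-(tert-butyldimethylsilyloxy)-5-hydroxy-2,6-dimethylnona-6,8-dien-3-one | CC(C)C(=O)C[C@H](O)/C(C)=C/C(=C)O[Si](C)(C)C(C)(C)C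
F4 | step 7 | primary allylic acetate of 13 (8-acetoxymethyl-4,6-diol) | O[C@H]1CC(COC(C)=O)=CC[C@]2(C)[C@@H](O[Si](C)(C)C(C)(C)C)C[C@](O)(C(C)C)[C@@H]12
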